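## The problem

The target is a 6,7-seco-ent-kauranoid (atoms carry kaurane numbers). Ring A (C1–C5, C10) is joined only through the quaternary spiro carbon C10 to a δ-lactone (C10, C20, O, C7, C8, C9). The lactone is cis-fused along C8–C9 to a bicyclo[3.2.1]octanone built from ring C (C8, C9, C11, C12, C13, C14) and ring D (C8, C14, C13, C16, C15).

There are seven stereocentres (C1, C5, C10, C9, C8, C13, C16). Two are quaternary, and C8 lies between the lactone carbonyl C7 and the ketone C15. C5 and C10 are neighbours with no earlier centre to lean on, so they must be set in absolute terms. Once they stand, each later centre can be relayed: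

- the C5 branch (ester C6 next to the C4 gem-dimethyl group) shields one face of the lactone and so directs C9 and C8;
- C8 dictates C13, because the bridge can close only one way;
- the open exo face of ring D sets C16;
- the chair of ring A sets C1.

Several groups are fragile. The α-acyl lactone at C8 is open to retro-Claisen cleavage by hydroxide, alkoxide or hydrazine. C16 is epimerisable and carries its methyl group on the more crowded endo side. The C1 acetate can be lost or can shift to a free C20 hydroxyl. The C6 carboxyl is cis to C20 and would lactonise onto a free C20 hydroxyl unless it is a bulky ester. Strong base, hydrazine and hydride therefore have to be used before the C7/C8/C15 unit is attached, and the end of the route has to be neutral or acidic.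

The enabling feature is the C5–C10 bond: C6 is cis to the oxymethylene C20 and trans to C9. This is the imprint of a suprafacial addition across an E alkene that carries formyl C9 and CH2O–C20 on C10 and the ester C6 on C5. The other four ring A atoms, C1–C4, form the diene, and an oxygen at C3 gives the handle for the C4 methyl groups and, after transposition, for the C1 oxygen.

## Retrosynthesis

**C16 and the final saturation (31 ⇐ 30 ⇐ 29 ⇐ 26).** The C16–H and C11/C12–H bonds are cut first. Target 31 is traced to dienone acid 30, which carries a C16=C17 methylene and a C11=C12 alkene, so that the epimerisable centre is made last and under neutral hydrogenation. Acid 30 comes from tert-butyl ester 29, and 29 from ketone 26 by α-methylenation (cut C16=C17). Carrying a C16 methyl through ring D closure was rejected, because closure and equilibration would favour the exo methyl. Hydrogen delivered to the open exo face places the methyl endo, as required.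

**Ring D (26 ⇐ 24).** The C13–C16 bond is cut. The methyl ketone in 24 is the only enolisable ketone, and its enol ether lies over the C12=C13 alkene. The neighbouring cut at C8–C15 would instead ask for a quaternary centre to be made at the end. Compound 24 has one ring and one stereocentre fewer. The forward step must close at C13, not C12, and leave the C11=C12 alkene.

**Ring C (24 ⇐ 22 + 23).** The C8–C14 and C9–C11 bonds are cut together as a Diels–Alder addition of butadiene 23 to acyl lactone 22. This cut creates the quaternary C8 and C9 in one step and leaves the C12=C13 alkene that ring D closure needs. A stepwise annulation would have to set C8 against C9 separately. The forward step needs the diene on the lactone face on the C1 side, away from C5.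

**Lactone (22 ⇐ 20 ⇐ 18 + 19).** The C8=C9 alkene is cut by a Knoevenagel disconnection and the C20–O–C7 ester by acylation. C7, C8, C15 and C16 then come from one acetoacetyl unit (dioxinone 19), which brings C15 in at the ketone level. Compound 18 is a monocyclic ring A with a free C20 hydroxyl and C9 masked as an acetal. The forward steps need neutral conditions so that the C1 acetate stays in place.

**C1 oxygen (18 ⇐ 17 ⇐ 16 ⇐ 15 ⇐ 14 ⇐ 13 ⇐ 12).** The C1–O bond is traced to hydride reduction of the C1 ketone 15, with saturation of C2=C3. Ketone 15 comes by 1,3-transposition (Wharton product 14, epoxy ketone 13) from the C3 enone 12. Direct oxygen delivery to C1 of 12 was rejected: a nucleophile is expected anti to the axial C20 group, which is the wrong epimer. Hydride from that same open face places the hydroxyl cis to C20, as required. The same sequence removes the C3 oxygen.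

**C4 methyl groups (12 ⇐ 11 ⇐ 10 ⇐ 9).** The two C4–CH3 bonds are cut. In enone 10, C2 is vinylic and C10 is quaternary, so C4 is the only enolisable carbon. The formyl group is masked as the dimethyl acetal 11. Enone 10 comes from silyl enol ether 9 by dehydrogenation. Alkylating a saturated C3 ketone would give C2/C4 mixtures.

**Ring A (9 ⇐ 6 + 8).** The C1–C10 and C4–C5 bonds are cut. This single cut removes the ring and both C5 and C10, leaving two achiral partners, the E enal ester 6 and the silyloxydiene 8. The forward step must be enantioselective and regioselective (C4 to C5).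

**Partners (6 ⇐ 5 ⇐ 3 ⇐ 1 + 2 + 4; 8 ⇐ 7).** The formyl C=O of 6 is traced to the vinyl group of dienoate 5, and the C3–vinyl bond of 5 to syn-carbocupration of ynoate 3 with vinylmagnesium bromide 4. Ynoate 3 comes from propargyl ether 1 and Boc2O 2. A shorter olefination of benzyloxyacetone followed by allylic oxidation was rejected: it leaves both the alkene geometry and the site of oxidation (CH3 or CH2OBn) open. Diene 8 comes from enone 7 in one step.

## Roads not taken

**Alternative 1:** The cut is at C13–C14 and C8–C15. The substrate is the α-methylene lactone A1, which carries on C9 a chain ending in a silyl-substituted allylic acetate. Pd(PPh3)4 would ionise the acetate, and desilylation would give a trimethylenemethane complex. Its C13 terminus would add to C14, and the C8 enolate would close on C15, giving the bridged methylene compound A2.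

- Merits: rings C and D and the quaternary C8 form in one step, and the C16 exocyclic alkene arrives without a separate methylenation. In this respect it is better than the chosen plan, which spends steps 17–19 on the same ground.
- Weak points: C15 arrives as CH2 and needs allylic oxidation next to C8. A bridging cycloaddition with a substituted trimethylenemethane terminus has open regiochemistry and open facial control at C8. A1 already contains ring A with C1, C5, C10 and C9, so the hardest stereochemical problem is left untouched.
- Comparison: the chosen plan sets C5 and C10 catalytically at the start and brings C15 in at the ketone level.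

**Alternative 2:** The cut is at C10–C20. The substrate is phenol A3, a 4-substituted phenol on C9 of the bicyclic ketone, with a chloromethyl ester on C7. Cs2CO3 would form the phenoxide, whose para carbon displaces chloride to give the spirodienone lactone A4.

- Merits: the spiro centre is made in one step from a flat ring, with no stereochemical demand at that step, and the bicyclic half can be prepared separately. This is more convergent than the chosen plan.
- Weak points: C10 becomes stereogenic only when the two enone arms of A4 are told apart. C6 is missing and must be added by conjugate addition at C5, on the face cis to C20, next to a quaternary carbon. The C4 methyl groups, the C1 oxygen and removal of the C3 oxygen still follow, so ring A needs at least as many steps as here, with weaker control. The chloromethyl ester is also labile to carbonate.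
- Comparison: the chosen plan delivers C5, C10 and C6 with the right relation in its key step.

**Alternative 3:** The cut is at C5–C10. The substrate is epoxy alcohol A5, a cyclopentanol (C1) that carries C5 and a spiro-epoxide at C10/C20. Et2AlCl would open the epoxide at C10, and C5 would migrate from C1 to C10, giving hydroxymethyl ketone A6.

- Merits: the quaternary C10 forms stereospecifically, and the product carries the C1 carbonyl and the free C20 hydroxyl directly. Here it is better than the chosen plan, which needs steps 9–12 to move oxygen from C3 to C1.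
- Weak points: A5 requires both halves in enantioenriched form, a C5 centre next to a ketone on the way, and an epoxide of defined configuration beside a tertiary carbinol. The migration of the hindered C5 competes with migration of C2 and with hydride shift. C6 is at the alcohol level, C15 is a ketal and C7 a methyl ester, so three more adjustments follow.
- Comparison: the chosen plan makes C5 and C10 together from achiral materials in one catalytic step, with C6 already at the acid level and C9 and C20 differentiated from the outset.

Key step: step 5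

Assumption: with the formyl-bound, s-trans enal, the (S)-configured oxazaborolidinium cation is taken to leave the Si face of C10 open, which gives (1R,6R)-9. If the sense of induction is the opposite, the (R)-catalyst is used and nothing else changes.

## Route

Step 1
Reactants: 1 benzyl prop-2-yn-1-yl ether; 2 di-tert-butyl dicarbonate
Product: 3 tert-butyl 4-(benzyloxy)but-2-ynoate
Conditions: n-BuLi, THF, −78 °C; then 2, −78 → 0 °C; H2O
Reagents that add atoms: none
Why: Acylation of a lithium acetylide with Boc2O is a standard entry to tert-butyl alkynoates; the benzyl ether is inert.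

Step 2
Reactants: 3 tert-butyl 4-(benzyloxy)but-2-ynoate; 4 vinylmagnesium bromide
Product: 5 tert-butyl (2Z)-3-[(benzyloxy)methyl]penta-2,4-dienoate
Conditions: 4 (2.0 equiv), CuBr·SMe2 (1.0 equiv), THF, −78 °C; then MeOH, aq NH4Cl, −78 °C
Reagents that add atoms: none
Why: syn-Carbocupration of an ynoate puts vinyl on the carbon bearing CH2OBn and copper on the α-carbon; protonation with retention leaves vinyl trans and CH2OBn cis to the ester, and the cold quench prevents isomerisation of the alkenylcopper.

Step 3
Reactants: 5 tert-butyl (2Z)-3-[(benzyloxy)methyl]penta-2,4-dienoate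
Product: 6 tert-butyl (2E)-4-(benzyloxy)-3-formylbut-2-enoate
Conditions: O3 (1 equiv), CH2Cl2, −78 °C; then Me2S, −78 °C → rt
Reagents that add atoms: ozone, [O-][O+]=O
Why: Ozonolysis takes the electron-richer terminal vinyl group of a 2,4-dienoate before the ester-conjugated alkene (the sorbate-to-fumaraldehydate pattern), giving the enal with formyl trans to the ester.

Step 4
Reactants: 7 but-3-en-2-one
Product: 8 2-(triisopropylsilyloxy)buta-1,3-diene
Conditions: TIPSOTf, Et3N, Et2O, 0 °C → rt
Reagents that add atoms: triisopropylsilyl trifluoromethanesulfonate, CC(C)[Si](C(C)C)(C(C)C)OS(=O)(=O)C(F)(F)F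
Why: Soft enolisation and O-silylation of the methyl ketone gives the known, storable 2-silyloxydiene.

Step 5
Reactants: 6 tert-butyl (2E)-4-(benzyloxy)-3-formylbut-2-enoate; 8 2-(triisopropylsilyloxy)buta-1,3-diene
Product: 9 tert-butyl (1R,6R)-6-[(benzyloxy)methyl]-6-formyl-3-[(triisopropylsilyl)oxy]cyclohex-3-ene-1-carboxylate
Conditions: (S)-3,3-diphenyl-1-(2-methylphenyl)tetrahydro-1H,3H-pyrrolo[1,2-c][1,3,2]oxazaborole (20 mol %), HNTf2 (17 mol %), CH2Cl2, −78 °C
Reagents that add atoms: none
Why: The protonated oxazaborolidine binds the formyl oxygen of 6 (s-trans enal held by a formyl C–H···O contact) and lowers the LUMO of the C10=C5 alkene. Diene 8 then adds in a concerted but asynchronous [4+2] cycloaddition, the reaction type established for α-substituted enals with 2-silyloxydienes under chiral oxazaborolidinium catalysis. Its nucleophilic CH2 next to the silyloxy carbon (C4) bonds first to the enal β-carbon C5, and C1 bonds to C10. Ring A closes by this intermolecular cycloaddition, suprafacial on both partners, as a cyclohexene with the enol ether at C2=C3. C10 is set by the catalyst, whose aryl group covers one face of the bound enal so that the diene reaches the open face. C5 follows from C10 because the E geometry of 6 is transferred, leaving formyl C9 trans and C20 cis to the ester C6. The step needs enantiofacial selection, the 1,4 regiochemistry and activation at formyl instead of ester; the more basic aldehyde oxygen secures the binding site, and the silyloxy group polarises the diene so that C4 pairs with C5. The tert-butyl ester and the benzyl ether are spectators at −78 °C.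

Step 6
Reactants: 9 tert-butyl (1R,6R)-6-[(benzyloxy)methyl]-6-formyl-3-[(triisopropylsilyl)oxy]cyclohex-3-ene-1-carboxylate
Product: 10 tert-butyl (1R,2R)-2-[(benzyloxy)methyl]-2-formyl-5-oxocyclohex-3-ene-1-carboxylate
Conditions: Pd(OAc)2 (1.1 equiv), MeCN, 40 °C
Reagents that add atoms: none
Why: Saegusa–Ito oxidation; the palladium enolate at C2 can lose a β-hydrogen only from C1, so the C1=C2–C3=O enone forms regiospecifically and blocks C2 against later enolisation.

Step 7
Reactants: 10 tert-butyl (1R,2R)-2-[(benzyloxy)methyl]-2-formyl-5-oxocyclohex-3-ene-1-carboxylate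
Product: 11 tert-butyl (1R,2R)-2-[(benzyloxy)methyl]-2-(dimethoxymethyl)-5-oxocyclohex-3-ene-1-carboxylate
Conditions: HC(OMe)3, CeCl3·7H2O (cat.), MeOH, rt
Reagents that add atoms: trimethyl orthoformate, COC(OC)OC
Why: Lanthanide-catalysed acetalisation is selective for an aldehyde over a conjugated ketone; the acetal shields C9 from the base, peroxide, hydrazine and hydride of steps 8–12.

Step 8
Reactants: 11 tert-butyl (1R,2R)-2-[(benzyloxy)methyl]-2-(dimethoxymethyl)-5-oxocyclohex-3-ene-1-carboxylate
Product: 12 tert-butyl (1S,2R)-2-[(benzyloxy)methyl]-2-(dimethoxymethyl)-6,6-dimethyl-5-oxocyclohex-3-ene-1-carboxylate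
Conditions: LDA, THF, −78 °C, then MeI; second portion of LDA, DMPU, MeI, −78 → −20 °C (same flask)
Reagents that add atoms: iodomethane, CI
Why: Twofold kinetic α′-alkylation of an enone; C4 is the only enolisable carbon of the ketone (C2 is vinylic, C10 is quaternary), and its protons are removed before the hindered ester α-proton at C5, so C5 is not disturbed.

Step 9
Reactants: 12 tert-butyl (1S,2R)-2-[(benzyloxy)methyl]-2-(dimethoxymethyl)-6,6-dimethyl-5-oxocyclohex-3-ene-1-carboxylate
Product: 13 tert-butyl 2-[(benzyloxy)methyl]-2-(dimethoxymethyl)-3,4-epoxy-6,6-dimethyl-5-oxocyclohexane-1-carboxylate (epoxide on the C9 face; epimer expected to predominate)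
Conditions: 30% H2O2, NaOH (cat.), MeOH, 0 °C
Reagents that add atoms: hydrogen peroxide, OO
Why: Weitz–Scheffer epoxidation; hydroperoxide should add to C1 anti to the axial C20 group, as in steroidal 1-en-3-ones, but either epoxide serves because C1 becomes a ketone in step 11.

Step 10
Reactants: 13 tert-butyl 2-[(benzyloxy)methyl]-2-(dimethoxymethyl)-3,4-epoxy-6,6-dimethyl-5-oxocyclohexane-1-carboxylate
Product: 14 tert-butyl 2-[(benzyloxy)methyl]-2-(dimethoxymethyl)-3-hydroxy-6,6-dimethylcyclohex-4-ene-1-carboxylate (hydroxyl trans to the benzyloxymethyl group)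
Conditions: N2H4·H2O, AcOH (cat.), MeOH, 0 °C → rt
Reagents that add atoms: none
Why: Wharton transposition (hydrazone, epoxide opening, loss of N2) moves oxygen from C3 to C1 and leaves C2=C3; it is precedented on 4,4-dimethyl ring A epoxy ketones, and the tert-butyl ester resists hydrazinolysis.

Step 11
Reactants: 14 tert-butyl 2-[(benzyloxy)methyl]-2-(dimethoxymethyl)-3-hydroxy-6,6-dimethylcyclohex-4-ene-1-carboxylate
Product: 15 tert-butyl 2-[(benzyloxy)methyl]-2-(dimethoxymethyl)-6,6-dimethyl-3-oxocyclohex-4-ene-1-carboxylate
Conditions: Dess–Martin periodinane, NaHCO3, CH2Cl2, rt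
Reagents that add atoms: none
Why: Dess–Martin oxidation of the allylic alcohol; both C1 epimers converge on the transposed enone.

Step 12
Reactants: 15 tert-butyl 2-[(benzyloxy)methyl]-2-(dimethoxymethyl)-6,6-dimethyl-3-oxocyclohex-4-ene-1-carboxylate
Product: 16 tert-butyl 2-[(benzyloxy)methyl]-2-(dimethoxymethyl)-3-hydroxy-6,6-dimethylcyclohexane-1-carboxylate (hydroxyl cis to the benzyloxymethyl group and to the ester)
Conditions: NaBH4 (excess), NiCl2·6H2O (20 mol %), MeOH–THF, 0 °C
Reagents that add atoms: none
Why: Nickel boride saturates C2=C3 and borohydride reduces the C1 ketone. In the ring A chair with C20 axial, hydride enters axially from the C9 face, anti to the axial CH2OBn group, and gives the equatorial C1 alcohol cis to C20, the sense known for 1-oxo steroids. The benzyl ether, acetal and ester are untouched.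

Step 13
Reactants: 16 tert-butyl 2-[(benzyloxy)methyl]-2-(dimethoxymethyl)-3-hydroxy-6,6-dimethylcyclohexane-1-carboxylate
Product: 17 tert-butyl 3-acetoxy-2-[(benzyloxy)methyl]-2-(dimethoxymethyl)-6,6-dimethylcyclohexane-1-carboxylate
Conditions: Ac2O, DMAP, Et3N, CH2Cl2, rt
Reagents that add atoms: acetic anhydride, CC(=O)OC(C)=O
Why: DMAP-catalysed acetylation of the hindered secondary alcohol installs the C1 acetate of the target, which also protects C1 for the rest of the route.

Step 14
Reactants: 17 tert-butyl 3-acetoxy-2-[(benzyloxy)methyl]-2-(dimethoxymethyl)-6,6-dimethylcyclohexane-1-carboxylate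
Product: 18 tert-butyl 3-acetoxy-2-(dimethoxymethyl)-2-(hydroxymethyl)-6,6-dimethylcyclohexane-1-carboxylate
Conditions: H2 (1 atm), Pd(OH)2/C, EtOAc, rt
Reagents that add atoms: none
Why: Neutral hydrogenolysis of the benzyl ether; without acid or base the acetate should not shift to C20–OH, and the tert-butyl ester is too hindered to lactonise onto it.

Step 15
Reactants: 18 tert-butyl 3-acetoxy-2-(dimethoxymethyl)-2-(hydroxymethyl)-6,6-dimethylcyclohexane-1-carboxylate; 19 2,2,6-trimethyl-4H-1,3-dioxin-4-one
Product: 20 tert-butyl 3-acetoxy-2-(dimethoxymethyl)-6,6-dimethyl-2-[(3-oxobutanoyloxy)methyl]cyclohexane-1-carboxylate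
Conditions: toluene, 110 °C
Reagents that add atoms: none
Why: Thermal cycloreversion of 19 gives acetylketene, which the primary alcohol traps as the acetoacetate (C7, C8, C15, C16); no base is present, so the acetate stays on C1.

Step 16
Reactants: 20 tert-butyl 3-acetoxy-2-(dimethoxymethyl)-6,6-dimethyl-2-[(3-oxobutanoyloxy)methyl]cyclohexane-1-carboxylate
Product: 22 tert-butyl 11-acetoxy-4-acetyl-8,8-dimethyl-3-oxo-2-oxaspiro[5.5]undec-4-ene-7-carboxylate, via formyl acetoacetate 21 (not isolated)
Conditions: TsOH·H2O (10 mol %), acetone–H2O, rt; solvent exchange; piperidine (cat.), AcOH (cat.), CH2Cl2, 4 Å MS, rt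
Reagents that add atoms: none
Why: Mild acid frees the C9 aldehyde while the tert-butyl ester and acetate survive; intramolecular Knoevenagel condensation of the acetoacetate then forms C8=C9 and closes the six-membered lactone, and the quaternary C10 prevents double-bond migration.

Step 17
Reactants: 22 tert-butyl 11-acetoxy-4-acetyl-8,8-dimethyl-3-oxo-2-oxaspiro[5.5]undec-4-ene-7-carboxylate; 23 buta-1,3-diene
Product: 24 tert-butyl ester of the ring C cyclohexene adduct (spiro lactone cis-fused to a cyclohex-3-ene with C12=C13; acetyl on C8; C11 and C14 on the C1 face of the lactone)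
Conditions: 23 (excess), ZnCl2 (1.0 M in Et2O, 1.5 equiv), CH2Cl2, −20 °C → rt, sealed vessel
Reagents that add atoms: none
Why: The Lewis acid chelates the α-acyl lactone, a doubly activated dienophile of the 2-acyl enone type, and butadiene adds suprafacially to form C8–C14 and C9–C11. The diene should come from the lactone face on the C1 side, away from C5 with its tert-butoxycarbonyl group and the adjacent C4 gem-dimethyl group, which sets C9 and the quaternary C8.

Step 18
Reactants: 24 tert-butyl ester of the ring C cyclohexene adduct
Product: 26 tert-butyl ester of the bicyclo[3.2.1]octenone lactone (C13–C16 bond closed; C15 ketone; C11=C12), via trimethylsilyl enol ether 25 (not isolated)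
Conditions: LiHMDS, TMSCl, THF, −78 °C; then Pd(OAc)2 (1.1 equiv), MeCN, rt
Reagents that add atoms: none
Why: The methyl ketone is silylated at its only enolisable site; Pd(OAc)2 then gives a palladium enolate that inserts the C12=C13 alkene in the 5-exo sense and eliminates a β-hydrogen from C11 (Kende cyclisation of a silyl enol ether onto a ring alkene). C13 can only form on the face that carries the C8 acyl bridge.

Step 19
Reactants: 26 tert-butyl ester of the bicyclo[3.2.1]octenone lactone
Product: 29 tert-butyl ester of the 16-methylene-15-ketone (C16=C17; C11=C12), via Mannich base 27 (not isolated), via trimethylammonium iodide 28 (not isolated)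
Conditions: LiHMDS, THF, −78 °C; Me2N=CH2+ I−, −78 → 0 °C; then MeI, CH2Cl2, rt; then DBU, rt
Reagents that add atoms: N,N-dimethylmethyleneiminium iodide, C=[N+](C)C.[I-]
Why: Mannich methylenation; the C16 protons are the most acidic in 26, the enolate traps the iminium salt, and quaternisation followed by elimination gives the exocyclic enone, a routine operation on bicyclo[3.2.1]octanones of this family.

Step 20
Reactants: 29 tert-butyl ester of the 16-methylene-15-ketone
Product: 30 16-methylene-15-oxo-11-ene C6 carboxylic acid (the free acid of 29)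
Conditions: TFA, CH2Cl2, 0 °C
Reagents that add atoms: none
Why: Acidolysis of the tert-butyl ester; the acetate, lactone and enone are stable to cold TFA, and no base-sensitive centre exists yet.

Step 21
Reactants: 30 16-methylene-15-oxo-11-ene C6 carboxylic acid
Product: 31 target CNP0161834.1 (1-acetoxy-15-oxo-6,7-seco-ent-kauran-7,20-olid-6-oic acid with the C1 acetate cis to C20 and the C16 methyl endo)
Conditions: H2 (1 atm), Pd/C, EtOAc, rt
Reagents that add atoms: none
Why: Catalytic hydrogenation saturates C11=C12 and C16=C17; hydrogen should reach C16 from the exo face of ring D, away from the C11–C12 bridge, so that the methyl ends endo (cis to C12) as in the target, and the neutral medium leaves C16 unepimerised.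

## Compound list

1 | benzyl prop-2-yn-1-yl ether | C#CCOCc1ccccc1 | starting material
2 | di-tert-butyl dicarbonate | CC(C)(C)OC(=O)OC(=O)OC(C)(C)C | starting material
3 | tert-butyl 4-(benzyloxy)but-2-ynoate | CC(C)(C)OC(=O)C#CCOCc1ccccc1 | intermediate
4 | vinylmagnesium bromide | C=C[Mg]Br | starting material
5 | tert-butyl (2Z)-3-[(benzyloxy)methyl]penta-2,4-dienoate | C=C/C(COCc1ccccc1)=C/C(=O)OC(C)(C)C | intermediate
6 | tert-butyl (2E)-4-(benzyloxy)-3-formylbut-2-enoate | O=C/C(COCc1ccccc1)=C/C(=O)OC(C)(C)C | intermediate
7 | but-3-en-2-one | CC(=O)C=C | starting material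
8 | 2-(triisopropylsilyloxy)buta-1,3-diene | C=CC(=C)O[Si](C(C)C)(C(C)C)C(C)C | intermediate
9 | tert-butyl (1R,6R)-6-[(benzyloxy)methyl]-6-formyl-3-[(triisopropylsilyl)oxy]cyclohex-3-ene-1-carboxylate | O=C[C@]1(COCc2ccccc2)CC=C(O[Si](C(C)C)(C(C)C)C(C)C)C[C@H]1C(=O)OC(C)(C)C | intermediate
10 | tert-butyl (1R,2R)-2-[(benzyloxy)methyl]-2-formyl-5-oxocyclohex-3-ene-1-carboxylate | O=C[C@]1(COCc2ccccc2)C=CC(=O)C[C@H]1C(=O)OC(C)(C)C | intermediate
11 | tert-butyl (1R,2R)-2-[(benzyloxy)methyl]-2-(dimethoxymethyl)-5-oxocyclohex-3-ene-1-carboxylate | COC(OC)[C@]1(COCc2ccccc2)C=CC(=O)C[C@H]1C(=O)OC(C)(C)C | intermediate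
12 | tert-butyl (1S,2R)-2-[(benzyloxy)methyl]-2-(dimethoxymethyl)-6,6-dimethyl-5-oxocyclohex-3-ene-1-carboxylate | COC(OC)[C@]1(COCc2ccccc2)C=CC(=O)C(C)(C)[C@H]1C(=O)OC(C)(C)C | intermediate
13 | C1,C2-epoxide of 12, oxygen on the C9 face (epimer expected to predominate) | COC(OC)[C@]1(COCc2ccccc2)[C@@H]3O[C@@H]3C(=O)C(C)(C)[C@H]1C(=O)OC(C)(C)C | intermediate
14 | tert-butyl 2-[(benzyloxy)methyl]-2-(dimethoxymethyl)-3-hydroxy-6,6-dimethylcyclohex-4-ene-1-carboxylate, hydroxyl trans to CH2OBn | COC(OC)[C@]1(COCc2ccccc2)[C@H](O)C=CC(C)(C)[C@H]1C(=O)OC(C)(C)C | intermediate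
15 | tert-butyl 2-[(benzyloxy)methyl]-2-(dimethoxymethyl)-6,6-dimethyl-3-oxocyclohex-4-ene-1-carboxylate | COC(OC)[C@]1(COCc2ccccc2)C(=O)C=CC(C)(C)[C@H]1C(=O)OC(C)(C)C | intermediate
16 | tert-butyl 2-[(benzyloxy)methyl]-2-(dimethoxymethyl)-3-hydroxy-6,6-dimethylcyclohexane-1-carboxylate, hydroxyl cis to CH2OBn and to the ester | COC(OC)[C@]1(COCc2ccccc2)[C@@H](O)CCC(C)(C)[C@H]1C(=O)OC(C)(C)C | intermediate
17 | tert-butyl 3-acetoxy-2-[(benzyloxy)methyl]-2-(dimethoxymethyl)-6,6-dimethylcyclohexane-1-carboxylate | COC(OC)[C@]1(COCc2ccccc2)[C@@H](OC(C)=O)CCC(C)(C)[C@H]1C(=O)OC(C)(C)C | intermediate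
18 | tert-butyl 3-acetoxy-2-(dimethoxymethyl)-2-(hydroxymethyl)-6,6-dimethylcyclohexane-1-carboxylate | COC(OC)[C@]1(CO)[C@@H](OC(C)=O)CCC(C)(C)[C@H]1C(=O)OC(C)(C)C | intermediate
19 | 2,2,6-trimethyl-4H-1,3-dioxin-4-one | CC1=CC(=O)OC(C)(C)O1 | starting material
20 | tert-butyl 3-acetoxy-2-(dimethoxymethyl)-6,6-dimethyl-2-[(3-oxobutanoyloxy)methyl]cyclohexane-1-carboxylate | COC(OC)[C@]1(COC(=O)CC(C)=O)[C@@H](OC(C)=O)CCC(C)(C)[C@H]1C(=O)OC(C)(C)C | intermediate
21 | tert-butyl 3-acetoxy-2-formyl-6,6-dimethyl-2-[(3-oxobutanoyloxy)methyl]cyclohexane-1-carboxylate | O=C[C@]1(COC(=O)CC(C)=O)[C@@H](OC(C)=O)CCC(C)(C)[C@H]1C(=O)OC(C)(C)C | intermediate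
22 | tert-butyl 11-acetoxy-4-acetyl-8,8-dimethyl-3-oxo-2-oxaspiro[5.5]undec-4-ene-7-carboxylate (acetoxy, C20 and ester on one face of ring A) | CC(=O)O[C@H]1CCC(C)(C)[C@@H](C(=O)OC(C)(C)C)[C@@]12COC(=O)C(C(C)=O)=C2 | intermediate
23 | buta-1,3-diene | C=CC=C | starting material
24 | tert-butyl ester of the ring C cyclohexene adduct (C12=C13, acetyl on C8) | CC(=O)O[C@H]1CCC(C)(C)[C@@H](C(=O)OC(C)(C)C)[C@@]12COC(=O)[C@@]3(C(C)=O)CC=CC[C@@H]23 | intermediate
25 | trimethylsilyl enol ether of 24 at C15=C16 | CC(=O)O[C@H]1CCC(C)(C)[C@@H](C(=O)OC(C)(C)C)[C@@]12COC(=O)[C@@]3(C(=C)O[Si](C)(C)C)CC=CC[C@@H]23 | intermediate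
26 | tert-butyl ester of the bicyclo[3.2.1]octenone lactone (C13–C16 bond, C15 ketone, C11=C12) | CC(=O)O[C@H]1CCC(C)(C)[C@@H](C(=O)OC(C)(C)C)[C@@]12COC(=O)[C@@]13C[C@@H](C=C[C@H]12)CC3=O | intermediate
27 | C16 dimethylaminomethyl ketone (Mannich base of 26, aminomethyl exo) | CC(=O)O[C@H]1CCC(C)(C)[C@@H](C(=O)OC(C)(C)C)[C@@]12COC(=O)[C@@]13C[C@@H](C=C[C@H]12)[C@H](CN(C)C)C3=O | intermediate
28 | trimethylammonium iodide of 27 | CC(=O)O[C@H]1CCC(C)(C)[C@@H](C(=O)OC(C)(C)C)[C@@]12COC(=O)[C@@]13C[C@@H](C=C[C@H]12)[C@H](C[N+](C)(C)C)C3=O.[I-] | intermediate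
29 | tert-butyl ester of the 16-methylene-15-ketone (C16=C17, C11=C12) | CC(=O)O[C@H]1CCC(C)(C)[C@@H](C(=O)OC(C)(C)C)[C@@]12COC(=O)[C@@]13C[C@@H](C=C[C@H]12)C(=C)C3=O | intermediate
30 | 16-methylene-15-oxo-11-ene C6 carboxylic acid | CC(=O)O[C@H]1CCC(C)(C)[C@@H](C(=O)O)[C@@]12COC(=O)[C@@]13C[C@@H](C=C[C@H]12)C(=C)C3=O | intermediate
31 | CNP0161834.1 | CC(=O)O[C@H]1CCC(C)(C)[C@@H](C(=O)O)[C@@]12COC(=O)[C@@]13C[C@@H](CC[C@H]12)[C@@H](C)C3=O | target

## Step count and risk

Total: 21 steps. Longest linear sequence: 20 steps (steps 1–3 and 5–21, from 1); step 4 is a one-step side branch to diene 8.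

**Step 5 (key step).** The most likely failure is loss of enantiofacial control. The cationic boron may also bind the ester or benzyloxy oxygen, and an uncatalysed background addition of the very electron-poor enal is possible. Either would erode the selectivity or reverse the C4–C5 pairing.

The fallback replaces asymmetric catalysis by resolution. It sets out from 6 and 8 and returns at 10. The cycloaddition is run with EtAlCl2 (CH2Cl2, −78 °C) to give 9 as the racemate, that is together with its mirror image, tert-butyl (1S,6S)-6-[(benzyloxy)methyl]-6-formyl-3-[(triisopropylsilyl)oxy]cyclohex-3-ene-1-carboxylate F1. Oxidation as in step 6 gives 10 together with tert-butyl (1S,2S)-2-[(benzyloxy)methyl]-2-formyl-5-oxocyclohex-3-ene-1-carboxylate F2. Condensation of this pair with (1R,2R)-N,N′-dimethyl-1,2-diphenylethane-1,2-diamine (Et2O, 4 Å MS) gives two diastereomers: the (4R,5R)-1,3-dimethyl-4,5-diphenylimidazolidin-2-yl aminal of 10 F3 and the corresponding aminal of the enantiomer of 10 F4. These are separated on silica. Dilute aqueous HCl in ether then hydrolyses F3 to 10.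

**Step 17.** The cycloaddition may be sluggish at the neopentyl C9 of a trisubstituted dienophile. The acyl lactone or the diene could then oligomerise, or the lactone could react as a heterodiene. Facial discrimination between the C1 and C5 sides may also be incomplete, since an acetoxy group and an ester flank C9.

The fallback uses a far more nucleophilic diene and removes its oxygen afterwards. It sets out from 22 and returns at 24. Diene 8 adds to 22 (ZnCl2 or heat), its nucleophilic CH2 bonding to C9, to give the C12 triisopropylsilyl enol ether analogue of 24 F5. CsF and PhNTf2 in DME convert this regiospecifically into the C12 enol triflate F6. Reduction with Pd(OAc)2/PPh3 (cat.), Bu3N and HCO2H in DMF then gives 24.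

**Step 18.** The palladium enolate may cyclise at C12 as well as at C13, which would give a bicyclo[2.2.2]octane. It may also be protonated back to the ketone before it inserts the alkene.

The fallback closes ring D by a radical reaction. It sets out from 24 and returns at 26. Enol ether 25 is treated with N-iodosuccinimide to give the iodomethyl ketone of 24 F7. Iodine-atom-transfer cyclisation ((Bu3Sn)2 cat., hν, benzene) closes C16 onto C13 and leaves the C12 iodide of the bicyclo[3.2.1]octanone F8. DBU then eliminates HI towards C11, since C13 is a bridgehead, and gives 26.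

**Step 12.** Hydride may be delivered in part from the C20 face. Borohydride may also reduce the enone carbonyl first, while the ring is still a half-chair. Either would give the C1 epimer.

The fallback puts the hydride transfer under catalyst control. It sets out from 15 and returns at 16. Oxazaborolidine-catalysed borane reduction of 15 is used, with (R)-1-methyl-3,3-diphenyltetrahydro-1H,3H-pyrrolo[1,2-c][1,3,2]oxazaborole and catecholborane; this is the catalyst enantiomer that delivers hydride to the C9 face when C10 is the large group. It gives the allylic alcohol epimeric with 14 at C1 (hydroxyl cis to CH2OBn) F9. Diimide (2-nitrobenzenesulfonohydrazide, Et3N) then saturates C2=C3 without touching the benzyl ether and gives 16.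

**Step 21.** Hydrogen may be delivered in part to the endo face of the C16 methylene, more easily while C11=C12 is still unsaturated. That would give the exo methyl epimer.

The fallback sets C16 by kinetic protonation of an enolate. It sets out from 29 and returns at 31. Conjugate reduction of 29 with [(Ph3P)CuH]6, followed by a cold quench with a hindered proton source from the exo face, gives the tert-butyl ester with the C16 methyl endo and C11=C12 intact F10. Hydrogenation (H2, Pd/C) then gives the tert-butyl ester of the target F11, and TFA in CH2Cl2 gives 31.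

## Further compounds

F1 | step 5 | tert-butyl (1S,6S)-6-[(benzyloxy)methyl]-6-formyl-3-[(triisopropylsilyl)oxy]cyclohex-3-ene-1-carboxylate | O=C[C@@]1(COCc2ccccc2)CC=C(O[Si](C(C)C)(C(C)C)C(C)C)C[C@@H]1C(=O)OC(C)(C)C
F2 | step 5 | tert-butyl (1S,2S)-2-[(benzyloxy)methyl]-2-formyl-5-oxocyclohex-3-ene-1-carboxylate | O=C[C@@]1(COCc2ccccc2)C=CC(=O)C[C@@H]1C(=O)OC(C)(C)C
F3 | step 5 | (4R,5R)-1,3-dimethyl-4,5-diphenylimidazolidin-2-yl aminal of 10 | CN1[C@H](c2ccccc2)[C@@H](c3ccccc3)N(C)C1[C@]4(COCc5ccccc5)C=CC(=O)C[C@H]4C(=O)OC(C)(C)C
F4 | step 5 | (4R,5R)-1,3-dimethyl-4,5-diphenylimidazolidin-2-yl aminal of the enantiomer of 10 | CN1[C@H](c2ccccc2)[C@@H](c3ccccc3)N(C)C1[C@@]4(COCc5ccccc5)C=CC(=O)C[C@@H]4C(=O)OC(C)(C)C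
F5 | step 17 | C12 triisopropylsilyl enol ether analogue of 24 | CC(=O)O[C@H]1CCC(C)(C)[C@@H](C(=O)OC(C)(C)C)[C@@]12COC(=O)[C@@]3(C(C)=O)CC=C(O[Si](C(C)C)(C(C)C)C(C)C)C[C@@H]23
F6 | step 17 | C12 enol triflate analogue of 24 | CC(=O)O[C@H]1CCC(C)(C)[C@@H](C(=O)OC(C)(C)C)[C@@]12COC(=O)[C@@]3(C(C)=O)CC=C(OS(=O)(=O)C(F)(F)F)C[C@@H]23
F7 | step 18 | iodomethyl ketone of 24 | CC(=O)O[C@H]1CCC(C)(C)[C@@H](C(=O)OC(C)(C)C)[C@@]12COC(=O)[C@@]3(C(=O)CI)CC=CC[C@@H]23
F8 | step 18 | C12 iodide of the bicyclo[3.2.1]octanone (either C12 epimer) | CC(=O)O[C@H]1CCC(C)(C)[C@@H](C(=O)OC(C)(C)C)[C@@]12COC(=O)[C@@]13C[C@@H](C(I)C[C@H]12)CC3=O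
F9 | step 12 | C1 epimer of 14 (hydroxyl cis to CH2OBn) | COC(OC)[C@]1(COCc2ccccc2)[C@@H](O)C=CC(C)(C)[C@H]1C(=O)OC(C)(C)C
F10 | step 21 | tert-butyl ester with C16 methyl endo and C11=C12 | CC(=O)O[C@H]1CCC(C)(C)[C@@H](C(=O)OC(C)(C)C)[C@@]12COC(=O)[C@@]13C[C@@H](C=C[C@H]12)[C@@H](C)C3=O
F11 | step 21 | tert-butyl ester of the target | CC(=O)O[C@H]1CCC(C)(C)[C@@H](C(=O)OC(C)(C)C)[C@@]12COC(=O)[C@@]13C[C@@H](CC[C@H]12)[C@@H](C)C3=O
A1 | alternative 1 | α-methylene lactone with the silyl allylic acetate chain on C9 (C13 configuration open) | CC(=O)O[C@H]1CCC(C)(C)[C@@H](C(=O)OC(C)(C)C)[C@@]12COC(=O)C(=C)[C@H]2CCC([Si](C)(C)C)C(=C)COC(C)=O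
A2 | alternative 1 | bicyclo[3.2.1]octane lactone with C16 exocyclic methylene | CC(=O)O[C@H]1CCC(C)(C)[C@@H](C(=O)OC(C)(C)C)[C@@]12COC(=O)[C@@]13C[C@@H](CC[C@H]12)C(=C)C3
A3 | alternative 2 | C9 4-hydroxyphenyl bicyclo[3.2.1]octanone chloromethyl ester | ClCOC(=O)[C@@]13C[C@@H](CC[C@H]1c4ccc(O)cc4)CC3=O
A4 | alternative 2 | spirocyclohexadienone lactone | O=C1C=CC2(C=C1)COC(=O)[C@@]13C[C@@H](CC[C@H]12)CC3=O
A5 | alternative 3 | cyclopentanol spiro-epoxide (2,3-epoxy alcohol; C1 carbinol configuration open) | OC1(CCC(C)(C)[C@H]1CO[Si](C)(C)C(C)(C)C)[C@]2(CO2)[C@@H]3CC[C@@H]4C[C@@]3(C(=O)OC)C5(OCCO5)[C@@H]4C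
A6 | alternative 3 | ring A hydroxymethyl ketone with quaternary C10 | O=C1CCC(C)(C)[C@@H](CO[Si](C)(C)C(C)(C)C)[C@]1(CO)[C@@H]2CC[C@@H]3C[C@@]2(C(=O)OC)C4(OCCO4)[C@@H]3C
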